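**Retrosynthetic overview**

1. Target 43 comes from spiro pyranone 36 by O-methylation, conjugate reduction, removal of the C3 carbonyl and loss of methanol (C5=C6). 36 comes from tertiary furfuryl alcohol 33 by Achmatowicz ring expansion. The feature used: pyran O1, C2 and C3–C6 are the carbinol oxygen, the hydroxylated lactone α-carbon C11 and the four ring carbons C2–C5 of a 2,4-disubstituted furan.
2. 33 comes from 32 by enolate hydroxylation on the convex lactone face; 32 from bromofuran 30 and alkylzinc 31 (Negishi, C7′–furan C4); 30 from lactone 18 and 2,4-dibromofuran (enolate arylation, C11–furan C2).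
3. Lactone 18 (cis-decalin, 5β-H) comes from iodolactonisation of acid 16, made by Mukaiyama–Michael addition to enone 10; 10 comes from annulation of ring A onto acetoxy enone 6, derived from (S)-carvone.
4. Iodide 28 comes from an enantioselective Diels–Alder reaction of diene 20 with enal 23, which sets C10′ and C5′.
5. Ring order: ring A onto ring B (steps 3–4), γ-lactone (step 8), elemane cyclohexane (step 12, separate branch), pyran last (step 19).

Key step: step 19

**Remarks on the chemistry**

- Locants follow eudesmane numbering for the decalin lactone half (C11 = lactone α-carbon, C12 = lactone carbonyl) and primed elemane numbering for the cyclohexane half (C7′ carries the heterocycle). β is the face of the C10 methyl group.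
- The target SMILES has 5-H cis to the C10 methyl group (cis-decalin) and the elemane half in the series antipodal to (−)-β-elemene. Isoalantolactone and (−)-β-elemene therefore do not fit, and both halves are built.
- Assumption: the catalyst antipode in step 12 is assigned by analogy with the sense of induction known for 2-substituted acroleins (formyl C–H···O binding model); if the sense proves opposite, the antipodal catalyst is used.
- Centres that are destroyed later (C10 in 9, C11 in 30 and 32, C5/C6 of the pyran in 36–42, the carbinol carbon of 27/28) are carried as mixtures.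

**Part A: cis-decalin lactone 18**

Step 1
Reactants: 1 5-chloropent-1-yne
Product: 2 2-bromo-5-chloropent-1-ene
Conditions: HBr (33% in AcOH), Et4NBr, CH2Cl2, 40 °C
Reagents that add atoms: hydrogen bromide, Br
Why: Markovnikov hydrobromination of the terminal alkyne with the hydrogen dibromide salt puts bromine on the internal carbon and stops at the vinyl bromide, and the primary chloride is inert.

Step 2
Reactants: 3 (S)-carvone
Product: 6 (S)-acetoxy enone, via methoxy hydroperoxide 4 (not isolated), via peracetate 5 (not isolated)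
Conditions: O3, CH2Cl2/MeOH, NaHCO3, −78 °C; then Ac2O, Et3N, DMAP (cat.), 0 → 40 °C
Reagents that add atoms: ozone, O=[O+][O-]; methanol, CO
Why: Ozone attacks only the electron-rich isopropenyl group, methanol traps the carbonyl oxide, and after acetylation a Criegee rearrangement moves the ring carbon to oxygen with retention, so the carvone stereocentre becomes the acetoxy-bearing carbon unchanged.

Step 3
Reactants: 2 2-bromo-5-chloropent-1-ene; 6 (S)-acetoxy enone
Product: 9 chloroalkenyl enone, via Grignard reagent 7 (not isolated), via acetoxy ketone 8 (not isolated)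
Conditions: Mg, THF, 40 °C (from 2); CuBr·SMe2 (10 mol%), 6, THF, −78 → −40 °C; NH4Cl aq.; then DBU, CH2Cl2, 25 °C
Reagents that add atoms: none
Why: Copper-catalysed conjugate addition of the alkenyl Grignard reagent enters anti to the 5-acetoxy group, as is usual for 5-substituted cyclohexenones, and so sets C5, after which DBU removes acetic acid by E1cB elimination to give the enone.

Step 4
Reactants: 9 chloroalkenyl enone
Product: 10 cis-fused bicyclic enone
Conditions: LiN(iPr)2, THF, −78 °C; then DMPU, −78 → 25 °C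
Reagents that add atoms: none
Why: Kinetic deprotonation at the α′ carbon (C10) and intramolecular 6-exo-tet enolate alkylation by the primary chloride (methylenecyclohexane annulation) form the quaternary C10, and the tether on the neighbouring C5 can reach only its own face, so the ring fusion is cis (5β-H, 10β-CH3).

Step 5
Reactants: 10 cis-fused bicyclic enone; 11 1-(tert-butyldimethylsilyloxy)-1-methoxyethene
Product: 13 keto ester, via silyl enol ether 12 (not isolated)
Conditions: Tf2NH (2 mol%), CH2Cl2, −78 °C; then 1 M HCl, THF, 0 °C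
Reagents that add atoms: none
Why: The acid-catalysed Mukaiyama–Michael addition delivers the acetate unit to C7 from the convex β face of the cis-fused enone, anti to the C5–C4 bond, which sets C7 with the side chain cis to the angular methyl group.

Step 6
Reactants: 13 keto ester
Product: 14 enol triflate
Conditions: KN(SiMe3)2, THF, −78 °C; PhNTf2, −78 → 0 °C
Reagents that add atoms: N-phenylbis(trifluoromethanesulfonimide), O=S(=O)(N(c1ccccc1)S(=O)(=O)C(F)(F)F)C(F)(F)F
Why: The ketone can enolise only towards C8 because C10 is quaternary, so O-sulfonylation of the potassium enolate gives a single enol triflate.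

Step 7
Reactants: 14 enol triflate
Product: 15 alkene ester
Conditions: Pd(OAc)2 (5 mol%), PPh3 (10 mol%), HCO2H, Bu3N, DMF, 60 °C
Reagents that add atoms: none
Why: Palladium-catalysed hydride transfer from formate reduces the enol triflate to the C8=C9 alkene without touching the exocyclic methylene group or the ester.

Step 8
Reactants: 15 alkene ester
Product: 17 iodolactone, via carboxylic acid 16 (not isolated)
Conditions: LiOH, THF/H2O, 25 °C; then NaHCO3, I2, KI, 0 → 25 °C
Reagents that add atoms: iodine, II; lithium hydroxide, [Li+].[OH-]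
Why: Saponification and kinetic iodolactonisation (5-exo attack of the carboxylate on the iodonium ion of C8=C9) can only give the cis-fused γ-lactone, so the C8–O bond forms on the face of the C7 side chain with iodine trans at C9, while the remote exocyclic alkene has no internal nucleophile.

Step 9
Reactants: 17 iodolactone
Product: 18 lactone
Conditions: Bu3SnH, AIBN (cat.), toluene, 80 °C
Reagents that add atoms: none
Why: Radical chain dehalogenation removes the C9 iodine, and the secondary radical has no alkene placed for a 5-exo closure.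

**Part B: elemane iodide 28**

Step 10
Reactants: 19 methyl vinyl ketone
Product: 20 2-(triisopropylsilyloxy)buta-1,3-diene
Conditions: iPr3SiOTf, Et3N, Et2O, 0 → 25 °C
Reagents that add atoms: triisopropylsilyl trifluoromethanesulfonate, CC(C)[Si](OS(=O)(=O)C(F)(F)F)(C(C)C)C(C)C
Why: Soft enolisation of the methyl ketone with silyl triflate and amine gives the 2-silyloxydiene (silyl enol ether formation).

Step 11
Reactants: 21 2-(triphenylphosphoranylidene)propanal; 22 methylglyoxal
Product: 23 (E)-2-methyl-4-oxopent-2-enal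
Conditions: CH2Cl2/H2O, 25 °C
Reagents that add atoms: none
Why: The Wittig reaction of the stabilised formyl ylide takes place at the aldehyde carbonyl of methylglyoxal and gives the E trisubstituted alkene.

Step 12
Reactants: 20 2-(triisopropylsilyloxy)buta-1,3-diene; 23 (E)-2-methyl-4-oxopent-2-enal
Product: 24 Diels–Alder adduct
Conditions: (R)-3,3-diphenyl-1-(2-methylphenyl)tetrahydro-1H,3H-pyrrolo[1,2-c][1,3,2]oxazaborole·HNTf2 (20 mol%), CH2Cl2, −78 °C
Reagents that add atoms: none
Why: In this enantioselective Diels–Alder reaction the cationic oxazaborolidine binds the formyl group, the nucleophilic CH2 terminus next to the silyloxy carbon bonds to the unsubstituted carbon β to the aldehyde (para orientation), the E geometry of 23 places formyl and acetyl trans, and the shielded face of the bound enal fixes C10′ and C5′.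

Step 13
Reactants: 24 Diels–Alder adduct
Product: 25 triene silyl enol ether
Conditions: Ph3PCH3Br, KN(SiMe3)2, THF, −78 → 25 °C (24 added to excess ylide)
Reagents that add atoms: methyltriphenylphosphonium bromide, C[P+](c1ccccc1)(c1ccccc1)c1ccccc1.[Br-]
Why: Twofold Wittig methylenation turns the aldehyde and the methyl ketone into the vinyl and isopropenyl groups while the ring carbonyl stays masked as its silyl enol ether, and inverse addition at low temperature limits enolisation at C5′.

Step 14
Reactants: 25 triene silyl enol ether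
Product: 27 cyclohexanol, via ketone 26 (not isolated)
Conditions: Bu4NF, AcOH, THF, 0 °C; then NaBH4, MeOH, 0 °C
Reagents that add atoms: none
Why: Fluoride cleaves the silyl enol ether to the ketone and borohydride reduces it, and the configuration of the carbinol carbon does not matter because it is lost at the organozinc stage.

Step 15
Reactants: 27 cyclohexanol
Product: 28 cyclohexyl iodide
Conditions: I2, PPh3, imidazole, CH2Cl2, 0 → 25 °C
Reagents that add atoms: iodine, II
Why: Appel-type iodination replaces the secondary hydroxyl group by iodide.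

**Part C: union, key step and endgame**

Step 16
Reactants: 18 lactone; 29 2,4-dibromofuran
Product: 30 α-(4-bromofuran-2-yl) lactone
Conditions: LiN(SiMe3)2, THF, −78 °C; ZnCl2; then 29, Pd(dba)2 (3 mol%), P(t-Bu)3 (6 mol%), THF, 25 °C
Reagents that add atoms: none
Why: In this palladium-catalysed α-arylation of the lactone zinc enolate, oxidative addition takes the more reactive C2–Br bond of the dibromofuran and the weakly basic zinc enolate avoids diarylation and Claisen condensation, while the C11 configuration is left open because step 18 planarises it again.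

Step 17
Reactants: 28 cyclohexyl iodide; 30 α-(4-bromofuran-2-yl) lactone
Product: 32 α-furyl lactone, via alkylzinc iodide 31 (not isolated)
Conditions: Zn, LiCl, THF, 40 °C (from 28); then 30, Pd(OAc)2 (3 mol%), CPhos (6 mol%), THF/toluene, 25 °C
Reagents that add atoms: none
Why: Negishi coupling of the secondary alkylzinc iodide with the remaining C4–Br bond uses a biarylphosphine that suppresses β-hydride isomerisation, and the cyclohexyl–metal intermediates settle in the equatorial position, so the furan should end cis to the equatorial isopropenyl group (C7′ S).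

Step 18
Reactants: 32 α-furyl lactone
Product: 33 tertiary furfuryl alcohol
Conditions: KN(SiMe3)2, THF, −78 °C; 2-(phenylsulfonyl)-3-phenyloxaziridine, −78 °C; NH4Cl aq.
Reagents that add atoms: 2-(phenylsulfonyl)-3-phenyloxaziridine, O=S(=O)(N1OC1c1ccccc1)c1ccccc1
Why: In this enolate hydroxylation the oxaziridine reaches the planar furyl-conjugated C11 from the convex face of the cis-fused bicyclic lactone, anti to C6, so the hydroxyl ends syn to H-7 and the furan on the concave face, as C11 of the target requires.

Step 19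
Reactants: 33 tertiary furfuryl alcohol
Product: 36 spiro 6-hydroxy-2H-pyran-3(6H)-one, via dihydrofuran diol 34 (not isolated), via enedione 35 (not isolated)
Conditions: NBS (1.05 equiv), NaHCO3, NaOAc, THF/H2O (4:1), 0 °C
Reagents that add atoms: water, O
Why: NBS brominates the electron-rich 2,4-dialkylfuran at its free C5 and water adds at C2 to give the 2,5-dioxygenated dihydrofuran 34, which opens to the Z ene-dicarbonyl compound 35, whose aldehyde is then captured by the tertiary C11 hydroxyl to form the O1–C6 bond. The closest known reaction type is the Achmatowicz rearrangement of tertiary 2-furylcarbinols, α-hydroxy esters included. The one ring closed, the pyranone, forms by a 6-exo-trig lactolisation in which the Z geometry inherited from the furan holds the aldehyde next to the hydroxyl. No lasting stereocentre is made, since C6 is an anomeric mixture that step 24 removes and the spiro centre C11 from step 18 is not touched. The selectivity needed is oxidation of the furan in the presence of the vinyl, isopropenyl and exocyclic methylene groups. It rests on the far higher nucleophilicity of the furan, on one equivalent of NBS at 0 °C and on the buffer, which keeps acid away from the alkenes and the lactol.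

Step 20
Reactants: 36 spiro 6-hydroxy-2H-pyran-3(6H)-one
Product: 37 6-methoxy pyranone
Conditions: MeI, Ag2O, CH2Cl2, 25 °C, dark
Reagents that add atoms: iodomethane, CI
Why: Silver-oxide-promoted O-methylation fixes the lactol as its methyl acetal under non-basic conditions that spare the β-keto lactone.

Step 21
Reactants: 37 6-methoxy pyranone
Product: 38 saturated keto acetal
Conditions: [(Ph3P)CuH]6, H2O, benzene, 25 °C
Reagents that add atoms: none
Why: Conjugate reduction with the copper hydride hexamer transfers hydride only to C5 of the enone and leaves the isolated alkenes, the lactone and the acetal alone, and the new C5 centre is removed in step 24.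

Step 22
Reactants: 38 saturated keto acetal
Product: 39 tosylhydrazone
Conditions: TsNHNH2, PPTS (cat.), MeOH, 50 °C
Reagents that add atoms: 4-methylbenzenesulfonohydrazide, Cc1ccc(cc1)S(=O)(=O)NN
Why: Condensation of the C3 ketone, activated by the neighbouring ester and alkoxy groups, with the sulfonyl hydrazide gives the tosylhydrazone, and methanol as solvent keeps the methyl acetal intact.

Step 23
Reactants: 39 tosylhydrazone
Product: 42 deoxygenated acetal, via N-borylhydrazine 40 (not isolated), via alkyldiazene 41 (not isolated)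
Conditions: catecholborane, CHCl3, 0 °C; then NaOAc·3H2O, 60 °C
Reagents that add atoms: none
Why: Hydride addition to the C=N bond and acetate-induced loss of sulfinate give the alkyldiazene, which loses N2 to leave CH2 at C3 (tosylhydrazone reduction, a mild relative of the Wolff–Kishner deoxygenation), and the nearly neutral medium disfavours β-elimination of the ring oxygen.

Step 24
Reactants: 42 deoxygenated acetal
Product: 43 target CNP0353330.1
Conditions: Me3SiOTf, iPr2NEt, CH2Cl2, −20 → 25 °C
Reagents that add atoms: none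
Why: The silyl triflate ionises the exocyclic methoxy group to the cyclic oxocarbenium ion and the amine removes H-5, an acetal-to-enol-ether elimination that forms C5=C6 and erases the C5/C6 mixtures.

**Compound list**

1 | 5-chloropent-1-yne | ClCCCC#C | starting material
2 | 2-bromo-5-chloropent-1-ene | ClCCCC(Br)=C | intermediate
3 | (S)-(+)-carvone, (5S)-2-methyl-5-(prop-1-en-2-yl)cyclohex-2-en-1-one | CC1=CC[C@@H](CC1=O)C(C)=C | starting material
4 | (5S)-5-(1-hydroperoxy-1-methoxyethyl)-2-methylcyclohex-2-en-1-one (side-chain epimers) | CC1=CC[C@@H](CC1=O)C(C)(OC)OO | intermediate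
5 | 1-methoxy-1-[(1S)-4-methyl-5-oxocyclohex-3-en-1-yl]ethyl ethaneperoxoate | CC1=CC[C@@H](CC1=O)C(C)(OC)OOC(C)=O | intermediate
6 | (1S)-4-methyl-5-oxocyclohex-3-en-1-yl acetate | CC1=CC[C@@H](CC1=O)OC(C)=O | intermediate
7 | (5-chloropent-1-en-2-yl)magnesium bromide | ClCCCC(=C)[Mg]Br | intermediate
8 | (1S,3S)-3-(5-chloropent-1-en-2-yl)-4-methyl-5-oxocyclohexyl acetate (alkenyl trans to acetoxy; C4 epimers) | ClCCCC(=C)[C@H]1C[C@H](OC(C)=O)CC(=O)C1C | intermediate
9 | (5S)-5-(5-chloropent-1-en-2-yl)-6-methylcyclohex-2-en-1-one (C6 epimers) | ClCCCC(=C)[C@H]1CC=CC(=O)C1C | intermediate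
10 | (4aR,8aS)-8a-methyl-5-methylidene-4a,5,6,7,8,8a-hexahydronaphthalen-1(4H)-one (cis-fused) | C=C1CCC[C@]2(C)C(=O)C=CC[C@H]12 | intermediate
11 | 1-(tert-butyldimethylsilyloxy)-1-methoxyethene | COC(=C)O[Si](C)(C)C(C)(C)C | starting material
12 | methyl 2-[(2R,4aS,8aR)-4-(tert-butyldimethylsilyloxy)-4a-methyl-8-methylidene-1,2,4a,5,6,7,8,8a-octahydronaphthalen-2-yl]acetate | COC(=O)C[C@@H]1C=C(O[Si](C)(C)C(C)(C)C)[C@@]2(C)CCCC(=C)[C@H]2C1 | intermediate
13 | methyl 2-[(2S,4aS,8aR)-4a-methyl-8-methylidene-4-oxodecahydronaphthalen-2-yl]acetate | COC(=O)C[C@@H]1CC(=O)[C@@]2(C)CCCC(=C)[C@H]2C1 | intermediate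
14 | methyl 2-[(2R,4aS,8aR)-4a-methyl-8-methylidene-4-(trifluoromethylsulfonyloxy)-1,2,4a,5,6,7,8,8a-octahydronaphthalen-2-yl]acetate | COC(=O)C[C@@H]1C=C(OS(=O)(=O)C(F)(F)F)[C@@]2(C)CCCC(=C)[C@H]2C1 | intermediate
15 | methyl 2-[(2R,4aR,8aR)-4a-methyl-8-methylidene-1,2,4a,5,6,7,8,8a-octahydronaphthalen-2-yl]acetate | COC(=O)C[C@@H]1C=C[C@@]2(C)CCCC(=C)[C@H]2C1 | intermediate
16 | 2-[(2R,4aR,8aR)-4a-methyl-8-methylidene-1,2,4a,5,6,7,8,8a-octahydronaphthalen-2-yl]acetic acid | OC(=O)C[C@@H]1C=C[C@@]2(C)CCCC(=C)[C@H]2C1 | intermediate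
17 | (3aR,4aR,8aS,9S,9aS)-9-iodo-8a-methyl-5-methylidenedecahydronaphtho[2,3-b]furan-2(3H)-one (iodine trans to the lactone oxygen) | O=C1O[C@@H]2[C@@H](I)[C@@]4(C)CCCC(=C)[C@H]4C[C@@H]2C1 | intermediate
18 | (3aR,4aR,8aR,9aR)-8a-methyl-5-methylidenedecahydronaphtho[2,3-b]furan-2(3H)-one (5β-H, 7α-H, 8α-H, 10β-CH3) | O=C1O[C@@H]2C[C@@]4(C)CCCC(=C)[C@H]4C[C@@H]2C1 | intermediate
19 | methyl vinyl ketone | CC(=O)C=C | starting material
20 | 2-(triisopropylsilyloxy)buta-1,3-diene | C=CC(=C)O[Si](C(C)C)(C(C)C)C(C)C | intermediate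
21 | 2-(triphenylphosphoranylidene)propanal | CC(C=O)=P(c1ccccc1)(c1ccccc1)c1ccccc1 | starting material
22 | methylglyoxal | CC(=O)C=O | starting material
23 | (E)-2-methyl-4-oxopent-2-enal | O=C/C(C)=C/C(C)=O | intermediate
24 | (1S,6S)-6-acetyl-1-methyl-4-(triisopropylsilyloxy)cyclohex-3-ene-1-carbaldehyde | O=C[C@@]1(C)CC=C(O[Si](C(C)C)(C(C)C)C(C)C)C[C@@H]1C(C)=O | intermediate
25 | triisopropyl{[(4R,5R)-4-ethenyl-4-methyl-5-(prop-1-en-2-yl)cyclohex-1-en-1-yl]oxy}silane | C=C[C@@]1(C)CC=C(O[Si](C(C)C)(C(C)C)C(C)C)C[C@@H]1C(C)=C | intermediate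
26 | (3R,4R)-4-ethenyl-4-methyl-3-(prop-1-en-2-yl)cyclohexan-1-one | C=C[C@@]1(C)CCC(=O)C[C@@H]1C(C)=C | intermediate
27 | (3R,4R)-4-ethenyl-4-methyl-3-(prop-1-en-2-yl)cyclohexan-1-ol (C1 epimers) | C=C[C@@]1(C)CCC(O)C[C@@H]1C(C)=C | intermediate
28 | (1R,2R)-1-ethenyl-4-iodo-1-methyl-2-(prop-1-en-2-yl)cyclohexane (C4 epimers) | C=C[C@@]1(C)CCC(I)C[C@@H]1C(C)=C | intermediate
29 | 2,4-dibromofuran | Brc1coc(Br)c1 | starting material
30 | (3aR,4aR,8aR,9aR)-3-(4-bromofuran-2-yl)-8a-methyl-5-methylidenedecahydronaphtho[2,3-b]furan-2(3H)-one (C3 epimers) | Brc1coc(c1)C3C(=O)O[C@@H]4C[C@@]5(C)CCCC(=C)[C@H]5C[C@@H]43 | intermediate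
31 | iodo[(3R,4R)-4-ethenyl-4-methyl-3-(prop-1-en-2-yl)cyclohexyl]zinc | C=C[C@@]1(C)CCC([Zn]I)C[C@@H]1C(C)=C | intermediate
32 | lactone 18 carrying at C11 a 4-[(1S,3R,4R)-4-ethenyl-4-methyl-3-(prop-1-en-2-yl)cyclohexyl]furan-2-yl group (C11 epimers) | C=C[C@@]1(C)CC[C@H](c2coc(c2)C3C(=O)O[C@@H]4C[C@@]5(C)CCCC(=C)[C@H]5C[C@@H]43)C[C@@H]1C(=C)C | intermediate
33 | 11-hydroxy derivative of 32, (11S), hydroxyl syn to H-7 on the convex lactone face, furan on the concave face | C=C[C@@]1(C)CC[C@H](c2coc(c2)[C@]3(O)C(=O)O[C@@H]4C[C@@]5(C)CCCC(=C)[C@H]5C[C@@H]43)C[C@@H]1C(=C)C | intermediate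
34 | 2,5-dihydroxy-2,5-dihydrofuran from 33 (furan C2 and C5 each carry OH; mixture) | C=C[C@@]1(C)CC[C@H](C2=CC(O)(OC2O)[C@]3(O)C(=O)O[C@@H]4C[C@@]5(C)CCCC(=C)[C@H]5C[C@@H]43)C[C@@H]1C(=C)C | intermediate
35 | (Z)-ene-dicarbonyl compound from 33: C11(OH)–C(=O)–CH=C(cyclohexyl)–CHO | C=C[C@@]1(C)CC[C@H](/C(C=O)=C/C(=O)[C@]3(O)C(=O)O[C@@H]4C[C@@]5(C)CCCC(=C)[C@H]5C[C@@H]43)C[C@@H]1C(=C)C | intermediate
36 | spiro 6-hydroxy-2H-pyran-3(6H)-one: pyran C2 = lactone C11, C5 bears the (1S,3R,4R)-cyclohexyl group, C6–OH as anomer mixture | C=C[C@@]1(C)CC[C@H](C2=CC(=O)[C@]3(OC2O)C(=O)O[C@@H]4C[C@@]5(C)CCCC(=C)[C@H]5C[C@@H]43)C[C@@H]1C(=C)C | intermediate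
37 | 6-methoxy analogue of 36 (anomer mixture) | C=C[C@@]1(C)CC[C@H](C2=CC(=O)[C@]3(OC2OC)C(=O)O[C@@H]4C[C@@]5(C)CCCC(=C)[C@H]5C[C@@H]43)C[C@@H]1C(=C)C | intermediate
38 | 4,5-dihydro derivative of 37: spiro 6-methoxytetrahydropyran-3-one (C5/C6 mixture) | C=C[C@@]1(C)CC[C@H](C2CC(=O)[C@]3(OC2OC)C(=O)O[C@@H]4C[C@@]5(C)CCCC(=C)[C@H]5C[C@@H]43)C[C@@H]1C(=C)C | intermediate
39 | tosylhydrazone of 38 at C3 | C=C[C@@]1(C)CC[C@H](C2CC(=NNS(=O)(=O)c6ccc(C)cc6)[C@]3(OC2OC)C(=O)O[C@@H]4C[C@@]5(C)CCCC(=C)[C@H]5C[C@@H]43)C[C@@H]1C(=C)C | intermediate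
40 | N-(1,3,2-benzodioxaborol-2-yl)-N′-tosylhydrazine at C3 | C=C[C@@]1(C)CC[C@H](C2CC(N(NS(=O)(=O)c6ccc(C)cc6)B7Oc8ccccc8O7)[C@]3(OC2OC)C(=O)O[C@@H]4C[C@@]5(C)CCCC(=C)[C@H]5C[C@@H]43)C[C@@H]1C(=C)C | intermediate
41 | alkyldiazene at C3 | C=C[C@@]1(C)CC[C@H](C2CC(N=N)[C@]3(OC2OC)C(=O)O[C@@H]4C[C@@]5(C)CCCC(=C)[C@H]5C[C@@H]43)C[C@@H]1C(=C)C | intermediate
42 | spiro 6-methoxytetrahydropyran with CH2 at C3 and C4 (C5/C6 mixture) | C=C[C@@]1(C)CC[C@H](C2CC[C@]3(OC2OC)C(=O)O[C@@H]4C[C@@]5(C)CCCC(=C)[C@H]5C[C@@H]43)C[C@@H]1C(=C)C | intermediate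
43 | CNP0353330.1, spiro 3,4-dihydro-2H-pyran | C=C[C@@]1(C)CC[C@H](C2=CO[C@@]3(CC2)C(=O)O[C@@H]2C[C@@]4(C)CCCC(=C)[C@H]4C[C@@H]23)C[C@@H]1C(=C)C | target

**Totals**

Total step count: 24. Longest linear sequence: 17 steps (steps 2–9 and 16–24, from (S)-carvone).

**Steps most likely to fail**

Step 19 (key step). Electrophilic bromine may also be consumed by the isopropenyl, vinyl and exocyclic methylene groups (bromohydrin formation), or the product enone may be brominated, so that oxidation of the furan does not stay selective. The fallback sets out from 33 and comes back at 36. It replaces halogenation by dye-sensitised photo-oxygenation: singlet oxygen (O2, tetraphenylporphyrin, CH2Cl2, −78 °C, visible light) adds across C2 and C5 of the furan in a [4+2] cycloaddition to give the furan endoperoxide F1, a reaction that is far faster than the ene reaction of singlet oxygen with 1,1-disubstituted or monosubstituted alkenes. Reduction with Me2S at −78 → 0 °C opens it to enedione 35, which closes to 36 as in the main route.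

Step 23. Condensation at the neopentyl C3 carbonyl may already be slow in step 22, and at the diazene stage the ring oxygen O1 may be lost by β-elimination, which would open the pyran; retro-Claisen cleavage of the β-keto lactone is a further drain. The fallback sets out from 38 and comes back at 42, bypassing steps 22 and 23. Reduction with NaBH4 and CeCl3·7H2O in MeOH at −40 °C gives the C3 alcohol F2. Acylation with O-phenyl chlorothionoformate, pyridine and DMAP in CH2Cl2 gives the O-phenyl thionocarbonate F3. Barton–McCombie deoxygenation (Bu3SnH, AIBN, toluene, 80 °C) then gives 42; the C3 radical has no alkene within reach of a 5-exo closure, and a β-alkoxy radical does not fragment.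

Step 12. The cationic boron catalyst may bind the ketone of 23 instead of the aldehyde, or the enone part of 23 may react as a 1-oxadiene with the silyl enol ether, so that regio- and enantiocontrol are eroded. The fallback sets out from 20 and comes back at 25. It uses commercial ethyl (E)-3-formylbut-2-enoate, a dienophile without a ketone, under the same catalyst to give the formyl ester adduct F4. Wittig methylenation (Ph3PCH3Br, KN(SiMe3)2) gives the vinyl ester F5. Me(MeO)NH·HCl with iPrMgCl in THF at −20 °C gives the N-methoxy-N-methylamide F6. MeMgBr in THF at 0 °C gives the methyl ketone F7, and a second Wittig methylenation gives 25.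

**Further compounds**

F1 | step 19 | furan 2,5-endoperoxide of 33 (2,3,7-trioxabicyclo[2.2.1]hept-5-ene) | C=C[C@@]1(C)CC[C@H](C2=CC6(OOC2O6)[C@]3(O)C(=O)O[C@@H]4C[C@@]5(C)CCCC(=C)[C@H]5C[C@@H]43)C[C@@H]1C(=C)C
F2 | step 23 | C3 alcohol from 38 (C3 epimers) | C=C[C@@]1(C)CC[C@H](C2CC(O)[C@]3(OC2OC)C(=O)O[C@@H]4C[C@@]5(C)CCCC(=C)[C@H]5C[C@@H]43)C[C@@H]1C(=C)C
F3 | step 23 | O-phenyl thionocarbonate of F2 | C=C[C@@]1(C)CC[C@H](C2CC(OC(=S)Oc6ccccc6)[C@]3(OC2OC)C(=O)O[C@@H]4C[C@@]5(C)CCCC(=C)[C@H]5C[C@@H]43)C[C@@H]1C(=C)C
F4 | step 12 | ethyl (1S,2S)-2-formyl-2-methyl-5-(triisopropylsilyloxy)cyclohex-4-ene-1-carboxylate | O=C[C@@]1(C)CC=C(O[Si](C(C)C)(C(C)C)C(C)C)C[C@@H]1C(=O)OCC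
F5 | step 12 | ethyl (1S,2R)-2-ethenyl-2-methyl-5-(triisopropylsilyloxy)cyclohex-4-ene-1-carboxylate | C=C[C@@]1(C)CC=C(O[Si](C(C)C)(C(C)C)C(C)C)C[C@@H]1C(=O)OCC
F6 | step 12 | (1S,2R)-2-ethenyl-N-methoxy-N,2-dimethyl-5-(triisopropylsilyloxy)cyclohex-4-ene-1-carboxamide | C=C[C@@]1(C)CC=C(O[Si](C(C)C)(C(C)C)C(C)C)C[C@@H]1C(=O)N(C)OC
F7 | step 12 | 1-[(1S,2R)-2-ethenyl-2-methyl-5-(triisopropylsilyloxy)cyclohex-4-en-1-yl]ethan-1-one | C=C[C@@]1(C)CC=C(O[Si](C(C)C)(C(C)C)C(C)C)C[C@@H]1C(C)=O
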